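**Numbering.** Benzofuran atoms are O1, C2, C3, C3a, C4–C7, C7a; ring A is the benzo ring, ring B the dihydrofuran, ring C the catechol. The lactone intermediates use isochromane numbering (C1 carbonyl, O2, C3, C4, C4a, C5–C8, C8a). Lactone C3, C4, C6, C8 and C8a become benzofuran C2, C3, C5, C7 and C7a. Compounds 1–16 are numbered as in the steps and the compound list.

## Analysis of the target

Compound 16 is a 2,3-dihydrobenzofuran in which ring A is fused to ring B, with catechol ring C on C2, a methyl ester on C3, an (E)-methyl propenoate on C5 and a free phenol on C7 next to the ring oxygen. It has two stereocentres, C2 and C3, both R, with the aryl and ester groups trans. C3 is benzylic and α to an ester, so it can be equilibrated, and trans is the more stable arrangement. C2 alone carries the absolute information. C2 is a benzylic ether carbon bearing a para-oxygenated aryl ring, so acid can ionise C2–O1 and base can open ring B from the C3 enolate by expelling the phenoxide; either event would scramble C2. The catechol and phenol are easily oxidised, the enoate is reducible and a Michael acceptor, and the two methyl esters exclude hydrolytic conditions late in the route. The difficulty is therefore not the skeleton, which an oxidative coupling of two caffeate units would give as a racemate, but setting C2 under reagent control and then keeping it. The strategy rests on the O1–C7a bond. With a carbonyl carbon placed between C7a and O1, ring B becomes a six-membered lactone, a 3-aryl-1-oxoisochromane-4-carboxylate with the same two stereocentres. That skeleton is the direct product of an aldol–lactonisation between a ring A homophthalic anhydride and a ring C aldehyde, a union that can be run catalytically and enantioselectively.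

## Retrosynthetic reasoning

**16 from 15.** The three O–benzyl bonds are cut last. Benzyl ethers pass through strong base, hot hydroxide and low-valent metal, and a boron Lewis acid with a cation scavenger removes them without touching the enoate or the esters. The forward step only has to avoid ionising C2–O1.

**15 from 13 and 14.** The C=C bond of the side chain is cut to aldehyde 13 and ylide 14. The enoate could not be carried earlier, since it would not survive benzylic metalation or zerovalent nickel. A stabilised ylide gives the E alkene under neutral conditions.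

**13 from 12.** The aldehyde is masked as the dioxolane of 12, which is inert to amide bases, hydroxide and nickel. In 12 the acetal is para to O1, so very mild acid is enough to remove it.

**12 from 11 (key disconnection).** The O1–C7a bond is cut and a carbonyl is inserted in the retrosynthetic sense, giving lactone 11. This is the only disconnection that leaves C2–O1, C2–C3 and both stereocentres untouched while turning ring B into a ring that a catalytic asymmetric annulation can make. The forward reaction must excise the lactone carbonyl and join the lactone oxygen to the aryl carbon without breaking the C–O bond at the stereocentre.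

**11 from 8 and 9 (through acid 10).** The lactone C3–C4 bond and the O2–C1 bond are cut, giving homophthalic anhydride 8 and aldehyde 9. Both stereocentres are set in this one step, and all four phenolic oxygens are already in place. The forward reaction needs catalyst control of both enolate and aldehyde faces, and a base-free esterification of 10.

**8 from 7, 6 and 5.** The anhydride comes from diacid 7, the diacid from diester 6, and in 6 the bond between the benzylic CH2 and its ester carbon is cut. This leads to ortho-toluate 5, whose methyl group is acidified by the neighbouring ester. One C–C bond formation makes the whole homophthalate.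

**5 from 4 and 3.** The acetal comes from aldehyde 4, and the aryl–CHO bond is cut to aryl triflate 3. A reductive carbonylation installs the one-carbon unit at the oxidation state needed.

**3 from 2 and 1.** The two phenols of methyl orsellinate 1 differ: the 2-OH is hydrogen-bonded to the ester, the 4-OH is free. Sulfonylation therefore goes to O4 (compound 2), and benzylation of the remaining phenol gives 3. The starting material supplies the ester, the methyl group and both oxygens of ring A in the right positions.

## Alternatives that were turned down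

**Alternative 1:** Ring A is disconnected at C3a–C4 and C7a–C7. In the forward sense the enolate of the lactone methyl (2R,3R)-2-[3,4-bis(tert-butyldimethylsilyloxy)phenyl]-5-oxooxolane-3-carboxylate A2 is silylated on oxygen. This electron-rich alkene undergoes a Diels–Alder reaction with 3,5-dibromo-2H-pyran-2-one A3, and the bridged adduct loses carbon dioxide and silanol to give methyl (2R,3R)-5,7-dibromo-2-[3,4-bis(tert-butyldimethylsilyloxy)phenyl]-2,3-dihydrobenzofuran-3-carboxylate A1.
- For: ring B and both stereocentres arrive intact from a small lactone, and pyrone cycloaddition with aromatisation is an established benzannulation. On precedent for the key reaction type it is stronger than the chosen route.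
- Against: enolisation of A2 must choose the lactone CH2 over the more acidic C–H next to the methyl ester. The ester enolate can expel the ring oxygen and destroy C2.
- Against: A1 has bromine at C7 where the target needs oxygen, and a second bromide at C5. Two aryl bromides must be told apart and one turned into a phenol on a base-sensitive ring B, so more steps follow the key step than the three needed here.
- In its place the chosen strategy offers the full oxygenation pattern from compound 1 and no site-selectivity problem.

**Alternative 2:** The C3–C3a bond is disconnected, leading back to the flavanone (2R)-8-acetoxy-6-bromo-2-(3,4-diacetoxyphenyl)chroman-4-one A5. A trivalent iodine oxidant in acidic orthoformate functionalises the CH2 next to the ketone, and ring A migrates from the ketal carbon to that carbon. The product is methyl (2R,3R)-7-acetoxy-5-bromo-2-(3,4-diacetoxyphenyl)-2,3-dihydrobenzofuran-3-carboxylate A4.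
- For: this ring contraction is a known reaction of flavanones, gives the trans ester directly, and is probably shorter. On precedent it is clearly stronger than the chosen key step.
- Against: the C2 aryl group competes as the migrating group, which is why ring C must carry deactivating acetates.
- Against: the C2 stereocentre of a flavanone is configurationally fragile. Reversible opening to the chalcone under the acidic oxidation conditions would erode the enantiomeric purity of A5 before it is transferred to A4.
- Against: the C5 bromide still needs a Heck coupling, and three acetates must be removed without opening ring B.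
- In its place the chosen strategy fixes both centres in one catalytic step, in a lactone with no reversible ring-opening that could racemise C2, and has no migration selectivity to manage.

**Alternative 3:** The C2–C3 bond is disconnected, leading to the aryldiazoacetate methyl 2-{5-bromo-3-(tert-butyldimethylsilyloxy)-2-[3,4-bis(tert-butyldimethylsilyloxy)benzyloxy]phenyl}-2-diazoacetate A7. A chiral dirhodium tetracarboxylate generates the carbenoid at C3, which inserts into a benzylic ether C–H bond. Base-mediated equilibration at C3 then gives methyl (2R,3R)-5-bromo-7-(tert-butyldimethylsilyloxy)-2-[3,4-bis(tert-butyldimethylsilyloxy)phenyl]-2,3-dihydrobenzofuran-3-carboxylate A6.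
- For: this insertion is known for 2-aryl-dihydrobenzofuran-3-carboxylates with high enantiocontrol, and it closes ring B and creates both centres in one step. On precedent and stereocontrol it is at least as strong as the chosen route.
- Against: A7 needs a ring A block with ether, silyloxy and bromide in defined positions plus a diazo transfer, so the precursor is longer.
- Against: the silyloxy group next to the ether oxygen crowds the insertion site, and the electron-rich ring C invites carbenoid addition to the arene.
- Against: the insertion favours the cis arrangement kinetically, so base is needed on a ring that opens under base. Catechol silyl ethers are fragile, and the bromide still needs a Heck coupling.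
- In its place the chosen strategy uses no diazo compound and no precious metal before the key step, takes three simple building blocks, and gives the trans compound directly. The price is an untested key step.

Key step: step 9

**Remarks on the chemistry.**
- The sense of induction of the cinchona squaramide in step 8 is not derived here. The quinine-based catalyst or its quinidine-based pseudo-enantiomer is taken, whichever delivers the (3R,4R) lactone.
- Nickel is used as a full equivalent in step 9, so that it also acts as the acceptor for the extruded CO.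

## Route

Step 1
Reactants: 1 methyl 2,4-dihydroxy-6-methylbenzoate (methyl orsellinate)
Product: 2 methyl 2-hydroxy-6-methyl-4-{[(trifluoromethyl)sulfonyl]oxy}benzoate
Conditions: Tf2O (1.05 equiv), pyridine, CH2Cl2, −20 → 0 °C
Reagents that add atoms: trifluoromethanesulfonic anhydride, O=S(=O)(OS(=O)(=O)C(F)(F)F)C(F)(F)F
Why: Selective O-sulfonylation of a resorcylate; the 2-OH is hydrogen-bonded to the ester carbonyl and flanked by it, so the free and more acidic 4-OH should react first.

Step 2
Reactants: 2 methyl 2-hydroxy-6-methyl-4-{[(trifluoromethyl)sulfonyl]oxy}benzoate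
Product: 3 methyl 2-(benzyloxy)-6-methyl-4-{[(trifluoromethyl)sulfonyl]oxy}benzoate
Conditions: BnBr, K2CO3, DMF, rt
Reagents that add atoms: benzyl bromide, BrCc1ccccc1
Why: Williamson ether synthesis; carbonate in DMF breaks the chelate of the remaining phenol, and the aryl triflate should tolerate mild carbonate at room temperature.

Step 3
Reactants: 3 methyl 2-(benzyloxy)-6-methyl-4-{[(trifluoromethyl)sulfonyl]oxy}benzoate
Product: 4 methyl 2-(benzyloxy)-4-formyl-6-methylbenzoate
Conditions: Pd(OAc)2 (5 mol%), dppp (5 mol%), CO (1 atm), Et3SiH, Et3N, DMF, 70 °C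
Reagents that add atoms: carbon monoxide, [C-]#[O+]
Why: Palladium-catalysed reductive carbonylation (formylation) of an aryl triflate; oxidative addition para to the ester is easy and the triflate has no ortho substituent, CO insertion gives the acyl palladium and the silane supplies hydride, with the chelating bisphosphine favouring insertion over direct reduction.

Step 4
Reactants: 4 methyl 2-(benzyloxy)-4-formyl-6-methylbenzoate
Product: 5 methyl 2-(benzyloxy)-4-(1,3-dioxolan-2-yl)-6-methylbenzoate
Conditions: HOCH2CH2OH, TsOH·H2O (cat.), toluene, reflux, Dean–Stark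
Reagents that add atoms: ethylene glycol, OCCO
Why: Acid-catalysed acetalisation with azeotropic removal of water; the doubly ortho-substituted benzoate should not transesterify.

Step 5
Reactants: 5 methyl 2-(benzyloxy)-4-(1,3-dioxolan-2-yl)-6-methylbenzoate
Product: 6 methyl 2-(benzyloxy)-4-(1,3-dioxolan-2-yl)-6-(2-methoxy-2-oxoethyl)benzoate
Conditions: LiN(iPr)2 (2.5 equiv), (MeO)2CO (1.5 equiv, added together with 5), THF, −78 → 0 °C; aq. NH4Cl
Reagents that add atoms: dimethyl carbonate, COC(=O)OC
Why: Lateral (benzylic) lithiation of an ortho-toluate followed by C-acylation; the methyl group ortho to the ester is the most acidic site, the anion is trapped in situ by the carbonate so that self-condensation is suppressed, and the second equivalent of base takes up the more acidic arylacetate product.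

Step 6
Reactants: 6 methyl 2-(benzyloxy)-4-(1,3-dioxolan-2-yl)-6-(2-methoxy-2-oxoethyl)benzoate
Product: 7 2-(benzyloxy)-6-(carboxymethyl)-4-(1,3-dioxolan-2-yl)benzoic acid
Conditions: KOH (excess), MeOH/H2O, reflux; then 0 °C, aq. KHSO4 to pH 3, EtOAc
Reagents that add atoms: potassium hydroxide, [K+].[OH-]
Why: Saponification of both esters, the hindered benzoate needing reflux; acetal and benzyl ether are inert to hydroxide, and the short cold acidification should spare the dioxolane, which is deactivated towards ionisation by the para carboxyl group.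

Step 7
Reactants: 7 2-(benzyloxy)-6-(carboxymethyl)-4-(1,3-dioxolan-2-yl)benzoic acid
Product: 8 8-(benzyloxy)-6-(1,3-dioxolan-2-yl)isochromane-1,3-dione
Conditions: DCC (1.05 equiv), CH2Cl2, 0 °C → rt; filtration
Reagents that add atoms: none
Why: Carbodiimide dehydration of a homophthalic acid to its six-membered cyclic anhydride under neutral conditions that leave the acetal alone.

Step 8
Reactants: 8 8-(benzyloxy)-6-(1,3-dioxolan-2-yl)isochromane-1,3-dione, 9 3,4-bis(benzyloxy)benzaldehyde
Product: 11 methyl (3R,4R)-8-(benzyloxy)-3-[3,4-bis(benzyloxy)phenyl]-6-(1,3-dioxolan-2-yl)-1-oxoisochromane-4-carboxylate, via lactone acid 10 (not isolated)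
Conditions: squaramide from 9-amino-9-deoxy-epi-quinine and 3,5-bis(trifluoromethyl)aniline (5–10 mol%), MTBE, −15 °C; then MeOH, TMSCHN2, −15 °C → rt
Reagents that add atoms: trimethylsilyldiazomethane, C[Si](C)(C)C=[N+]=[N-]
Why: Catalytic asymmetric formal [4+2] cycloaddition (Tamura-type aldol–lactonisation) of an enolisable homophthalic anhydride with an aldehyde; the quinuclidine forms the anhydride enolate, the squaramide N–H bonds hold both partners, and the aldolate closes onto C1 and frees the C4 carboxylic acid. The catalyst selects one face of the enolate and one face of the aldehyde, setting C3 and C4 together as the trans (3R,4R) pair, which is also the more stable one; TMSCHN2 then esterifies acid 10 without base.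

Step 9
Reactants: 11 methyl (3R,4R)-8-(benzyloxy)-3-[3,4-bis(benzyloxy)phenyl]-6-(1,3-dioxolan-2-yl)-1-oxoisochromane-4-carboxylate
Product: 12 methyl (2R,3R)-7-(benzyloxy)-2-[3,4-bis(benzyloxy)phenyl]-5-(1,3-dioxolan-2-yl)-2,3-dihydrobenzofuran-3-carboxylate
Conditions: Ni(cod)2 (1.0 equiv), Cy2PCH2CH2PCy2 (1.1 equiv), toluene, 150 °C, sealed tube, argon
Reagents that add atoms: none
Why: Proposed new method: zerovalent nickel bearing the electron-rich chelating bisphosphine should add oxidatively to the acyl C1–O2 bond of the lactone, which is held in the less stable s-cis ester geometry and has the C8 benzyloxy oxygen placed to bind the metal, giving a seven-membered acyl nickel alkoxide. Carbonyl de-insertion contracts this to a six-membered aryl nickel alkoxide with CO on the metal, and aryl–oxygen reductive elimination from this crowded, doubly ortho-substituted aryl nickel species closes ring B as a five-membered ring, by C(sp2)–O reductive elimination out of a six-membered nickelacycle (bond C8a–O2 of 11, which is C7a–O1 of 12). The closest known reaction type is the nickel- or palladium-catalysed decarbonylative conversion of aryl esters ArC(O)OAr' into diaryl ethers ArOAr' with the same kind of bisphosphine; new here is that the oxygen is a secondary benzylic alkoxide and that the ester is a lactone. No stereocentre is created: the C3–O2 bond is never broken, so C3 of 11 becomes C2 of 12 with its R configuration, and C4 becomes C3, already in the more stable trans arrangement. Because loss of CO from an ester is paid for only by entropy and by binding of CO to nickel, the metal is used as a full equivalent and serves as the CO acceptor. The step needs reductive elimination to be faster than β-hydride elimination or retro-aldol cleavage of the nickel alkoxide, and needs the acyl C–O bond to react before the benzylic C–O bonds; the small bite angle and bulk of the ligand leave no open cis site for β-hydride transfer, the five-membered closure is entropically favoured, and neither the benzyl ethers nor C3–O2 has the extended π-system that usually makes benzylic C–O insertion fast.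

Step 10
Reactants: 12 methyl (2R,3R)-7-(benzyloxy)-2-[3,4-bis(benzyloxy)phenyl]-5-(1,3-dioxolan-2-yl)-2,3-dihydrobenzofuran-3-carboxylate
Product: 13 methyl (2R,3R)-7-(benzyloxy)-2-[3,4-bis(benzyloxy)phenyl]-5-formyl-2,3-dihydrobenzofuran-3-carboxylate
Conditions: PPTS (cat.), acetone/H2O, 50 °C
Reagents that add atoms: water, O
Why: Mild acid hydrolysis of a dioxolane; the acetal now sits para to the ring oxygen O1 and should ionise easily, while an acid of this strength should not ionise the C2–O1 bond.

Step 11
Reactants: 13 methyl (2R,3R)-7-(benzyloxy)-2-[3,4-bis(benzyloxy)phenyl]-5-formyl-2,3-dihydrobenzofuran-3-carboxylate, 14 methyl (triphenylphosphoranylidene)acetate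
Product: 15 methyl (2R,3R)-7-(benzyloxy)-2-[3,4-bis(benzyloxy)phenyl]-5-[(E)-3-methoxy-3-oxoprop-1-en-1-yl]-2,3-dihydrobenzofuran-3-carboxylate
Conditions: toluene, 80 °C
Reagents that add atoms: none
Why: Wittig olefination with a stabilised ylide, which should give the (E)-enoate; the conditions are neutral, and C3 is in any case at its preferred trans position.

Step 12
Reactants: 15 methyl (2R,3R)-7-(benzyloxy)-2-[3,4-bis(benzyloxy)phenyl]-5-[(E)-3-methoxy-3-oxoprop-1-en-1-yl]-2,3-dihydrobenzofuran-3-carboxylate
Product: 16 methyl (2R,3R)-2-(3,4-dihydroxyphenyl)-7-hydroxy-5-[(E)-3-methoxy-3-oxoprop-1-en-1-yl]-2,3-dihydrobenzofuran-3-carboxylate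
Conditions: BCl3 (6 equiv), C6HMe5 (9 equiv), CH2Cl2, −78 °C; then MeOH
Reagents that add atoms: none
Why: Lewis-acid debenzylation of aryl benzyl ethers with pentamethylbenzene as a non-basic benzyl cation scavenger; at −78 °C the enoate and the methyl esters should be untouched, and no hydrogen is used, so the alkene and the benzylic C2–O1 bond are not reduced.

## Compound list

1 | methyl 2,4-dihydroxy-6-methylbenzoate (methyl orsellinate) | COC(=O)c1c(C)cc(O)cc1O | starting material
2 | methyl 2-hydroxy-6-methyl-4-{[(trifluoromethyl)sulfonyl]oxy}benzoate | COC(=O)c1c(C)cc(OS(=O)(=O)C(F)(F)F)cc1O | intermediate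
3 | methyl 2-(benzyloxy)-6-methyl-4-{[(trifluoromethyl)sulfonyl]oxy}benzoate | COC(=O)c1c(C)cc(OS(=O)(=O)C(F)(F)F)cc1OCc1ccccc1 | intermediate
4 | methyl 2-(benzyloxy)-4-formyl-6-methylbenzoate | COC(=O)c1c(C)cc(C=O)cc1OCc1ccccc1 | intermediate
5 | methyl 2-(benzyloxy)-4-(1,3-dioxolan-2-yl)-6-methylbenzoate | COC(=O)c1c(C)cc(C2OCCO2)cc1OCc1ccccc1 | intermediate
6 | methyl 2-(benzyloxy)-4-(1,3-dioxolan-2-yl)-6-(2-methoxy-2-oxoethyl)benzoate | COC(=O)Cc1cc(C2OCCO2)cc(OCc2ccccc2)c1C(=O)OC | intermediate
7 | 2-(benzyloxy)-6-(carboxymethyl)-4-(1,3-dioxolan-2-yl)benzoic acid | OC(=O)Cc1cc(C2OCCO2)cc(OCc2ccccc2)c1C(=O)O | intermediate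
8 | 8-(benzyloxy)-6-(1,3-dioxolan-2-yl)isochromane-1,3-dione | O=C1Cc2cc(C3OCCO3)cc(OCc3ccccc3)c2C(=O)O1 | intermediate
9 | 3,4-bis(benzyloxy)benzaldehyde | O=Cc1ccc(OCc2ccccc2)c(OCc2ccccc2)c1 | starting material
10 | (3R,4R)-8-(benzyloxy)-3-[3,4-bis(benzyloxy)phenyl]-6-(1,3-dioxolan-2-yl)-1-oxoisochromane-4-carboxylic acid | C1(OCCO1)c1cc(OCc3ccccc3)c2c(c1)[C@@H](C(=O)O)[C@H](c1ccc(OCc3ccccc3)c(OCc3ccccc3)c1)OC2=O | intermediate
11 | methyl (3R,4R)-8-(benzyloxy)-3-[3,4-bis(benzyloxy)phenyl]-6-(1,3-dioxolan-2-yl)-1-oxoisochromane-4-carboxylate | C1(OCCO1)c1cc(OCc3ccccc3)c2c(c1)[C@@H](C(=O)OC)[C@H](c1ccc(OCc3ccccc3)c(OCc3ccccc3)c1)OC2=O | intermediate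
12 | methyl (2R,3R)-7-(benzyloxy)-2-[3,4-bis(benzyloxy)phenyl]-5-(1,3-dioxolan-2-yl)-2,3-dihydrobenzofuran-3-carboxylate | C1(OCCO1)c1cc(OCc3ccccc3)c2c(c1)[C@@H](C(=O)OC)[C@H](c1ccc(OCc3ccccc3)c(OCc3ccccc3)c1)O2 | intermediate
13 | methyl (2R,3R)-7-(benzyloxy)-2-[3,4-bis(benzyloxy)phenyl]-5-formyl-2,3-dihydrobenzofuran-3-carboxylate | O=Cc1cc(OCc3ccccc3)c2c(c1)[C@@H](C(=O)OC)[C@H](c1ccc(OCc3ccccc3)c(OCc3ccccc3)c1)O2 | intermediate
14 | methyl (triphenylphosphoranylidene)acetate | COC(=O)C=P(c1ccccc1)(c1ccccc1)c1ccccc1 | starting material
15 | methyl (2R,3R)-7-(benzyloxy)-2-[3,4-bis(benzyloxy)phenyl]-5-[(E)-3-methoxy-3-oxoprop-1-en-1-yl]-2,3-dihydrobenzofuran-3-carboxylate | COC(=O)/C=C/c1cc(OCc3ccccc3)c2c(c1)[C@@H](C(=O)OC)[C@H](c1ccc(OCc3ccccc3)c(OCc3ccccc3)c1)O2 | intermediate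
16 | methyl (2R,3R)-2-(3,4-dihydroxyphenyl)-7-hydroxy-5-[(E)-3-methoxy-3-oxoprop-1-en-1-yl]-2,3-dihydrobenzofuran-3-carboxylate | COC(=O)/C=C/c1cc(O)c2c(c1)[C@@H](C(=O)OC)[C@H](c1ccc(O)c(O)c1)O2 | target

## Step count and least certain steps

Total: 12 steps. Longest linear sequence: 12 steps, from 1 to 16; 9 and 14 are bought.

**Step 9 (key step, proposed new method).**
- The lactone may not react at all, because oxidative addition into an acyl–oxygen bond with an alkoxide leaving group is harder than with the aryloxides used so far.
- Nickel may instead insert into the benzylic C3–O2 bond, and β-hydride elimination would then open the ring.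
- After the desired insertion, the nickel alkoxide may undergo β-hydride elimination or retro-aldol cleavage, or may stall because C–O reductive elimination from divalent nickel is slow.
- Fallback with known chemistry, from anhydride 8 back to 12, forming the same O1–C7a bond by copper catalysis:
  - Methanolysis of 8 opens the anhydride at the non-conjugated carbonyl and gives 2-(benzyloxy)-4-(1,3-dioxolan-2-yl)-6-(2-methoxy-2-oxoethyl)benzoic acid F1.
  - Decarboxylative ipso-iodination of this ortho-alkoxy benzoic acid (I2, K3PO4, MeCN, heat) gives methyl 2-[3-(benzyloxy)-5-(1,3-dioxolan-2-yl)-2-iodophenyl]acetate F2.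
  - Aldol addition of its lithium enolate (LiN(iPr)2, THF, −78 °C) to aldehyde 9 gives methyl 3-[3,4-bis(benzyloxy)phenyl]-2-[3-(benzyloxy)-5-(1,3-dioxolan-2-yl)-2-iodophenyl]-3-hydroxypropanoate F3 as a mixture of stereoisomers.
  - Dess–Martin oxidation gives methyl 3-[3,4-bis(benzyloxy)phenyl]-2-[3-(benzyloxy)-5-(1,3-dioxolan-2-yl)-2-iodophenyl]-3-oxopropanoate F4.
  - Noyori-type asymmetric transfer hydrogenation of the aryl ketone (RuCl(p-cymene)[(R,R)-TsDPEN], HCO2Na, H2O/CH2Cl2) gives methyl (3R)-3-[3,4-bis(benzyloxy)phenyl]-2-[3-(benzyloxy)-5-(1,3-dioxolan-2-yl)-2-iodophenyl]-3-hydroxypropanoate F5. Only the carbinol centre needs to be controlled.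
  - Intramolecular Ullmann-type O-arylation (CuI, 1,10-phenanthroline, Cs2CO3, toluene, 90 °C) closes ring B with the carbinol C–O bond intact. Equilibration at C3 under the basic conditions, if needed finished with DBU, should bring the ester trans and give 12.

**Step 8.**
- The electron-rich aldehyde 9 and the substituent next to the anhydride carbonyl may slow the catalysed addition. Self-condensation of the anhydride and the uncatalysed pathway would then compete and erode enantio- and diastereoselectivity.
- Fallback, from 8 and 9 back to 10: run the annulation with an achiral tertiary amine (iPr2NEt) to give racemic trans-8-(benzyloxy)-3-[3,4-bis(benzyloxy)phenyl]-6-(1,3-dioxolan-2-yl)-1-oxoisochromane-4-carboxylic acid F6. Resolve it by crystallisation of the 1-phenylethylammonium salt of the (3R,4R) acid F7, with the enantiomer of the amine that makes this salt the less soluble one. Cold acidification releases 10, which is esterified as in step 8.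

**Step 5.**
- The benzylic anion may attack the ester of a second molecule (self-condensation), or deprotonation may occur at the benzyl ether methylene with subsequent rearrangement.
- Fallback, from 5 back to 7: saponify 5 first to 2-(benzyloxy)-4-(1,3-dioxolan-2-yl)-6-methylbenzoic acid F8. Form the carboxylate/benzylic dianion with excess LiN(iPr)2, in which no electrophilic ester remains, and quench with CO2 to give diacid 7 directly.

**Step 12.**
- The Lewis acid may ionise the C2–O1 bond, leading to ring opening, epimerisation at C2 or capture of the cation by the scavenger. Cleavage of the catechol ethers may also be incomplete.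
- Fallback, from 12 back to 16, removing the benzyl groups before the alkene exists:
  - Hydrogenolysis of 12 (H2, Pd/C, EtOAc, rt) gives methyl (2R,3R)-2-(3,4-dihydroxyphenyl)-5-(1,3-dioxolan-2-yl)-7-hydroxy-2,3-dihydrobenzofuran-3-carboxylate F9.
  - Mild acid hydrolysis gives methyl (2R,3R)-2-(3,4-dihydroxyphenyl)-5-formyl-7-hydroxy-2,3-dihydrobenzofuran-3-carboxylate F10.
  - Wittig olefination of the free phenolic aldehyde with an excess of 14 gives 16.

**Step 3.**
- Hydride may be transferred to the aryl palladium species before CO inserts, which would remove the triflate without introducing the formyl group.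
- Fallback, from 3 back to 4: Suzuki–Miyaura coupling with potassium vinyltrifluoroborate (PdCl2(dppf), Et3N, n-PrOH, 80 °C) gives methyl 2-(benzyloxy)-4-ethenyl-6-methylbenzoate F11. Lemieux–Johnson cleavage (OsO4 cat., NaIO4, 2,6-lutidine, dioxane/H2O) gives 4.

## Further compounds

F1 | step 9 | 2-(benzyloxy)-4-(1,3-dioxolan-2-yl)-6-(2-methoxy-2-oxoethyl)benzoic acid | COC(=O)Cc1cc(C2OCCO2)cc(OCc2ccccc2)c1C(=O)O
F2 | step 9 | methyl 2-[3-(benzyloxy)-5-(1,3-dioxolan-2-yl)-2-iodophenyl]acetate | COC(=O)Cc1cc(C2OCCO2)cc(OCc2ccccc2)c1I
F3 | step 9 | methyl 3-[3,4-bis(benzyloxy)phenyl]-2-[3-(benzyloxy)-5-(1,3-dioxolan-2-yl)-2-iodophenyl]-3-hydroxypropanoate (mixture of stereoisomers) | COC(=O)C(c1cc(C2OCCO2)cc(OCc2ccccc2)c1I)C(O)c1ccc(OCc2ccccc2)c(OCc2ccccc2)c1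
F4 | step 9 | methyl 3-[3,4-bis(benzyloxy)phenyl]-2-[3-(benzyloxy)-5-(1,3-dioxolan-2-yl)-2-iodophenyl]-3-oxopropanoate | COC(=O)C(c1cc(C2OCCO2)cc(OCc2ccccc2)c1I)C(=O)c1ccc(OCc2ccccc2)c(OCc2ccccc2)c1
F5 | step 9 | methyl (3R)-3-[3,4-bis(benzyloxy)phenyl]-2-[3-(benzyloxy)-5-(1,3-dioxolan-2-yl)-2-iodophenyl]-3-hydroxypropanoate (both C2 epimers) | COC(=O)C(c1cc(C2OCCO2)cc(OCc2ccccc2)c1I)[C@@H](O)c1ccc(OCc2ccccc2)c(OCc2ccccc2)c1
F6 | step 8 | racemic trans-8-(benzyloxy)-3-[3,4-bis(benzyloxy)phenyl]-6-(1,3-dioxolan-2-yl)-1-oxoisochromane-4-carboxylic acid, (3R,4R) and (3S,4S) | C1(OCCO1)c1cc(OCc3ccccc3)c2c(c1)[C@@H](C(=O)O)[C@H](c1ccc(OCc3ccccc3)c(OCc3ccccc3)c1)OC2=O.C1(OCCO1)c1cc(OCc3ccccc3)c2c(c1)[C@H](C(=O)O)[C@@H](c1ccc(OCc3ccccc3)c(OCc3ccccc3)c1)OC2=O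
F7 | step 8 | 1-phenylethylammonium (3R,4R)-8-(benzyloxy)-3-[3,4-bis(benzyloxy)phenyl]-6-(1,3-dioxolan-2-yl)-1-oxoisochromane-4-carboxylate (configuration of the amine not encoded in the SMILES) | C1(OCCO1)c1cc(OCc3ccccc3)c2c(c1)[C@@H](C(=O)[O-])[C@H](c1ccc(OCc3ccccc3)c(OCc3ccccc3)c1)OC2=O.CC([NH3+])c1ccccc1
F8 | step 5 | 2-(benzyloxy)-4-(1,3-dioxolan-2-yl)-6-methylbenzoic acid | Cc1cc(C2OCCO2)cc(OCc2ccccc2)c1C(=O)O
F9 | step 12 | methyl (2R,3R)-2-(3,4-dihydroxyphenyl)-5-(1,3-dioxolan-2-yl)-7-hydroxy-2,3-dihydrobenzofuran-3-carboxylate | C1(OCCO1)c1cc(O)c2c(c1)[C@@H](C(=O)OC)[C@H](c1ccc(O)c(O)c1)O2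
F10 | step 12 | methyl (2R,3R)-2-(3,4-dihydroxyphenyl)-5-formyl-7-hydroxy-2,3-dihydrobenzofuran-3-carboxylate | O=Cc1cc(O)c2c(c1)[C@@H](C(=O)OC)[C@H](c1ccc(O)c(O)c1)O2
F11 | step 3 | methyl 2-(benzyloxy)-4-ethenyl-6-methylbenzoate | COC(=O)c1c(C)cc(C=C)cc1OCc1ccccc1
A1 | alternative 1 | methyl (2R,3R)-5,7-dibromo-2-[3,4-bis(tert-butyldimethylsilyloxy)phenyl]-2,3-dihydrobenzofuran-3-carboxylate | Brc1cc(Br)c2c(c1)[C@@H](C(=O)OC)[C@H](c1ccc(O[Si](C)(C)C(C)(C)C)c(O[Si](C)(C)C(C)(C)C)c1)O2
A2 | alternative 1 | methyl (2R,3R)-2-[3,4-bis(tert-butyldimethylsilyloxy)phenyl]-5-oxooxolane-3-carboxylate | O=C1C[C@@H](C(=O)OC)[C@H](c2ccc(O[Si](C)(C)C(C)(C)C)c(O[Si](C)(C)C(C)(C)C)c2)O1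
A3 | alternative 1 | 3,5-dibromo-2H-pyran-2-one | O=c1occ(Br)cc1Br
A4 | alternative 2 | methyl (2R,3R)-7-acetoxy-5-bromo-2-(3,4-diacetoxyphenyl)-2,3-dihydrobenzofuran-3-carboxylate | Brc1cc(OC(C)=O)c2c(c1)[C@@H](C(=O)OC)[C@H](c1ccc(OC(C)=O)c(OC(C)=O)c1)O2
A5 | alternative 2 | (2R)-8-acetoxy-6-bromo-2-(3,4-diacetoxyphenyl)chroman-4-one | O=C1C[C@H](c2ccc(OC(C)=O)c(OC(C)=O)c2)Oc2c(OC(C)=O)cc(Br)cc12
A6 | alternative 3 | methyl (2R,3R)-5-bromo-7-(tert-butyldimethylsilyloxy)-2-[3,4-bis(tert-butyldimethylsilyloxy)phenyl]-2,3-dihydrobenzofuran-3-carboxylate | Brc1cc(O[Si](C)(C)C(C)(C)C)c2c(c1)[C@@H](C(=O)OC)[C@H](c1ccc(O[Si](C)(C)C(C)(C)C)c(O[Si](C)(C)C(C)(C)C)c1)O2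
A7 | alternative 3 | methyl 2-{5-bromo-3-(tert-butyldimethylsilyloxy)-2-[3,4-bis(tert-butyldimethylsilyloxy)benzyloxy]phenyl}-2-diazoacetate | COC(=O)C(=[N+]=[N-])c1cc(Br)cc(O[Si](C)(C)C(C)(C)C)c1OCc1ccc(O[Si](C)(C)C(C)(C)C)c(O[Si](C)(C)C(C)(C)C)c1
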